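(All runs are simulated on assumed constants, and the scatter is random.)

**Early lead.** At early times Tuesday's run already shows right-handed substrate ahead, 44% against 30% at 5.00 min: the catalyst drains left-handed substrate and inversion refills it.

| flask | left-handed substrate | right-handed substrate | partner | precatalyst | added ligand | remark | time |
|---|---|---|---|---|---|---|---|
| Tuesday's | 0.013 M | 0.013 M | 0.044 M | 3 mM | 2.6 mM | run made earlier |  |
| Thursday's | 0.030 M | 0.030 M | 0.044 M | 3 mM | 2.6 mM | run made earlier |  |
| flask | 0.020 M | 0.020 M | 0.0440 M | 3.0 mM | 2.6 mM |  | 50 min |

| run | time / min | left-handed substrate / % | right-handed substrate / % | left-handed product / % |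
|---|---|---|---|---|
| Tuesday's | 5.00 | 30 | 44 | 24 |
| Tuesday's | 15.0 | 10 | 16 | 73 |
| Tuesday's | 25.0 | 5 | 6 | 87 |
| Tuesday's | 40.0 | 3 | 3 | 96 |
| Thursday's | 10.0 | 21 | 30 | 46 |
| Thursday's | 20.0 | 15 | 20 | 65 |
| Thursday's | 30.0 | 15 | 16 | 69 |
| Thursday's | 40.0 | 14 | 15 | 72 |

(each reading ± 1.5 percentage points)

- catalyst is single-handed; left-handed substrate and right-handed substrate are mirror images of each other, charged as a racemate, each of them at the stated concentration
- the numbers in the tables scatter with a standard deviation of 1.5 percentage points
- what may be going on: partner + catalyst + left-handed substrate -> catalyst + left-handed product; partner + catalyst + right-handed substrate -> catalyst + right-handed product; left-handed substrate <-> right-handed substrate; precatalyst -> catalyst; catalyst + added ligand <-> idle complex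
- an excess is the difference of the two amounts in percent of their sum
- an excess is below zero if the other one leads

- part of the left-handed substrate and right-handed substrate charged together that has reacted at 50 min
- excess of left-handed product over right-handed product in the product at 50 min
- excess of right-handed substrate over left-handed substrate among what is left of the two at 50 min

**The fork.** Here is the quick number, with one rule behind it. A left-handed substrate molecule either becomes product, at a pseudo-first-order rate q, or inverts, at constant k. Each inversion moves the gap between the substrates by two molecules, so where that gap holds steady, the drain equals two times the net inversion, and the excess e obeys e/(1−e) = q/(4k). Call this ratio the fork number. Here q scales with both [catalyst] and [partner]. With the precatalyst and added ligand charges the same, as in both runs and the flask, q follows [partner] once [catalyst] has stopped climbing, and not while precatalyst is still going over to catalyst.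

**Reading it.** Tuesday's run at 15.0 min reads e = 23.1% with 25.0 mM partner left, a fork number per unit of [partner] of 0.0120 mM⁻¹. This is a single noisy reading; Thursday's run at 10.0 min, taken earlier and perhaps with precatalyst still going over to catalyst, gives 0.0131 mM⁻¹.

**The forecast.** It gives 90% reacted, eP 97% and eS 8% (range 2% to 15%), holding that “Racemization keeps substrate excess small”. Its conversion leaves 8.00 mM partner in the flask, and the fork number then gives my own eS of 8.76%, slightly above the forecast's.

**The result.** The flask gives 93.9% reacted, eP 96.1% and eS 8.18%. All three stand within the tolerance, and eP and eS lie inside the forecast's ranges, but the conversion lies above the top of its range, 93%.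

    partner + catalyst + left-handed substrate → catalyst + left-handed product (k = 6230 M⁻² min⁻¹)
    partner + catalyst + right-handed substrate → catalyst + right-handed product (k = 89.7 M⁻² min⁻¹)
    left-handed substrate ⇌ right-handed substrate (k = 0.223 min⁻¹)
    precatalyst → catalyst (k = 0.196 min⁻¹)
    catalyst + added ligand ⇌ idle complex, settled at all times (K = 480 M⁻¹)

The half-life of left-handed substrate by inversion, forward step alone, is 3.1 min, short against 50 min. The forecast would fail with another charge: a neighbour with 0.011 M partner reaches only 27.5%, its partner, the limiting reagent, down to 0.054% of its charge. The fork number gives that neighbour an excess of 0.00716%, and it shows 0.0117%.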